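## Retrosynthetic overview
1. The last bond cut is C7–C8 (sp3–sp2). Diol-lactone 16 (C1–C7) and (E)-alkenyl iodide acetate 10 (C8–C15 plus furan) are joined by a blue-light Ir/Ni deoxygenative alkenylation.
2. In 10, C13–C14 comes from a Ni-electrocatalytic decarboxylative alkenylation and the 12E olefin from Zr-catalysed methylalumination. The 8E iodide comes from cross-metathesis with isopropenyl-Bpin followed by iododeboronation, and C10 is the CH of (S)-epichlorohydrin.
3. In 16, C5 is the oxirane CH of (R)-glycidate and C1–C3 come from a zinc homoenolate. C4 is set by chelation-controlled MeMgBr addition, and C6–C7 by vinyl-cuprate opening then ozonolysis/reduction.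
4. The furan and both oxiranes are bought. The γ-lactone is the only ring made (step 11), and no ring is formed after it.

Assumption: numbering runs C1 (lactone C=O) to C15, then furan. The SMILES decodes as 4S,5R,10S,8E,12E. Potassium (R)-glycidate (the L-serine-derived salt), 3-(furan-3-yl)propanoic acid and BrZnCH2CH2CO2Et are taken as catalogue items.

## Route

**Step 1**
Reactants: 1, (S)-epichlorohydrin
Product: 2, (S)-1-chloropent-4-yn-2-ol
Conditions: HC≡CH, n-BuLi, THF, −78 °C; BF3·OEt2; then 1, −78 °C
Reagents that add atoms: acetylene, C#C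
Why: This is a BF3-promoted (Yamaguchi–Hirao) SN2 opening of the epoxide by lithium acetylide at the unsubstituted CH2, and the C–O bond at the stereocentre (future C10) is not touched, so the bought configuration is carried over.

**Step 2**
Reactants: 2, (S)-1-chloropent-4-yn-2-ol
Product: 3, (S)-hex-1-en-5-yn-3-ol
Conditions: Me3S+I− (5 equiv), n-BuLi (4.8 equiv), THF, −20 °C → rt
Reagents that add atoms: trimethylsulfonium iodide, C[S+](C)C.[I-]
Why: The alkoxide closes to the terminal epoxide, dimethylsulfonium methylide opens it at CH2, and the betaine loses Me2S (sulfonium-ylide epoxide-to-allylic-alcohol homologation), while C10–O stays intact so the centre remains S.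

**Step 3**
Reactants: 3, (S)-hex-1-en-5-yn-3-ol
Product: 4, (3S,5E)-6-iodo-5-methylhexa-1,5-dien-3-ol
Conditions: Me3Al (3.5 equiv), Cp2ZrCl2 (0.3 equiv), CH2Cl2, 0 °C → rt; then I2, THF, −30 °C
Reagents that add atoms: trimethylaluminium, C[Al](C)C; iodine, II
Why: Negishi Zr-catalysed methylalumination adds Me and Al syn to the terminal alkyne only (Al terminal), and iodinolysis with retention gives the E-iodide that fixes the 12E geometry.

**Step 4**
Reactants: 5, 3-(furan-3-yl)propanoic acid
Product: 6, 1,3-dioxoisoindolin-2-yl 3-(furan-3-yl)propanoate (redox-active ester)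
Conditions: N-hydroxyphthalimide, DIC, DMAP (cat.), CH2Cl2, rt
Reagents that add atoms: N-hydroxyphthalimide, O=C1c2ccccc2C(=O)N1O
Why: This is a routine carbodiimide (Steglich-type) esterification that installs the reducible N–O trigger for decarboxylation.

**Step 5**
Reactants: 4, (3S,5E)-6-iodo-5-methylhexa-1,5-dien-3-ol; 6, redox-active ester (1.5 equiv)
Product: 7, (3S,5E)-8-(furan-3-yl)-5-methylocta-1,5-dien-3-ol
Conditions: NiCl2·6H2O (20 mol %), 2,2′-bipyridine (20 mol %), AgNO3 (0.3 equiv), DMF, (+)Mg/(−)RVC, undivided cell, constant current, rt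
Reagents that add atoms: none
Why: In this Ni-electrocatalytic decarboxylative alkenylation, cathodically fed low-valent Ni reduces 6 to the furyl-CH2CH2 radical and couples it with alkenyl–Ni from 4 with retention of olefin geometry, forming C13–C14; the free OH, vinyl group and furan are inert under these reductive conditions.

**Step 6**
Reactants: 7, (3S,5E)-8-(furan-3-yl)-5-methylocta-1,5-dien-3-ol
Product: 8, (2Z,4S,6E)-9-(furan-3-yl)-6-methyl-2-(4,4,5,5-tetramethyl-1,3,2-dioxaborolan-2-yl)nona-2,6-dien-4-ol (Bpin trans to the carbinol carbon)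
Conditions: isopropenyl-Bpin (3 equiv), Hoveyda–Grubbs II (5 mol %), 1,4-benzoquinone (10 mol %), CH2Cl2, 40 °C
Reagents that add atoms: isopropenylboronic acid pinacol ester, CC(=C)B1OC(C)(C)C(C)(C)O1
Why: In this olefin cross-metathesis only the monosubstituted alkene reacts (the trisubstituted alkene is inert and no viable ring-closing path exists), and the bulky Bpin ends up trans to C10, which sets the geometry needed for 8E.

**Step 7**
Reactants: 8, alkenyl boronate
Product: 9, (2E,4S,6E)-9-(furan-3-yl)-2-iodo-6-methylnona-2,6-dien-4-ol
Conditions: aq NaOH (3 equiv), then I2 (1.2 equiv), THF, 0 °C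
Reagents that add atoms: iodine, II
Why: Brown-type iododeboronation of the hydroxide "ate" complex proceeds with retention, placing I trans to C10; it is done before acetylation so that no ester meets hydroxide.

**Step 8**
Reactants: 9, iodo dienol
Product: 10, (2E,4S,6E)-9-(furan-3-yl)-2-iodo-6-methylnona-2,6-dien-4-yl acetate
Conditions: Ac2O, pyridine, DMAP (cat.), CH2Cl2, 0 °C → rt
Reagents that add atoms: acetic anhydride, CC(=O)OC(C)=O
Why: Standard O-acylation (no C–O cleavage, so C10 stays S) puts the only acetate in place before the C5 hydroxyl enters the molecule, so no differentiation of two alcohols is ever needed.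

**Step 9**
Reactants: 11, potassium (R)-oxirane-2-carboxylate
Product: 12, S-ethyl (R)-oxirane-2-carbothioate
Conditions: EtSH, EDC·HCl, DMAP (cat.), CH2Cl2, 0 °C → rt
Reagents that add atoms: ethanethiol, CCS
Why: Carbodiimide thioesterification under near-neutral conditions leaves the oxirane and its stereocentre (future C5) untouched.

**Step 10**
Reactants: 12, S-ethyl (R)-oxirane-2-carbothioate
Product: 13, ethyl 4-[(2R)-oxiran-2-yl]-4-oxobutanoate
Conditions: BrZnCH2CH2CO2Et (1.5 equiv), PdCl2(PPh3)2 (5 mol %), toluene/THF, rt
Reagents that add atoms: (3-ethoxy-3-oxopropyl)zinc bromide, CCOC(=O)CC[Zn]Br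
Why: In the Fukuyama ketone synthesis Pd inserts into C(acyl)–S and the mild zinc homoenolate delivers C1–C3 without over-addition or enolisation of the α-oxy centre.

**Step 11**
Reactants: 13, epoxy keto ester
Product: 14, (5S)-5-methyl-5-[(2R)-oxiran-2-yl]oxolan-2-one
Conditions: MeMgBr (1.15 equiv), Et2O/CH2Cl2, −78 → −20 °C; AcOH quench
Reagents that add atoms: methylmagnesium bromide, C[Mg]Br
Why: In this Cram-chelate addition Mg bridges the ketone O and the oxirane O, so Me attacks the face opposite the oxirane CH2 and sets 4S from the bought 5R centre; the tertiary alkoxide then closes onto the ethyl ester to form the γ-lactone.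

**Step 12**
Reactants: 14, epoxy lactone
Product: 15, (5S)-5-[(1R)-1-hydroxybut-3-en-1-yl]-5-methyloxolan-2-one
Conditions: vinylMgBr (2.2 equiv), CuBr·SMe2 (1.1 equiv), THF/Me2S, −40 → −20 °C
Reagents that add atoms: vinylmagnesium bromide, C=C[Mg]Br
Why: The organocuprate opens the epoxide by SN2 at the terminal CH2 (C6) and tolerates the lactone, and C5–O is not broken so C5 stays R.

**Step 13**
Reactants: 15, homoallylic alcohol lactone
Product: 16, (5S)-5-[(1R)-1,3-dihydroxypropyl]-5-methyloxolan-2-one
Conditions: O3, CH2Cl2/MeOH, −78 °C; then NaBH4, −78 → 0 °C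
Reagents that add atoms: ozone, [O-][O+]=O
Why: Ozonolysis with reductive work-up trims the vinyl group to the C7 primary alcohol, and the γ-lactone survives brief cold borohydride.

**Step 14**
Reactants: 16, diol lactone (1.5 equiv); 10, alkenyl iodide acetate
Product: 17, 10-acetylirciformonin B
Conditions: 16, N-aryl benzoxazolium BF4 salt (1.5 equiv), pyridine, MTBE, rt, 15 min; then 10, Ir(ppy)2(dtbbpy)PF6 (2 mol %), NiBr2·dtbbpy (10 mol %), quinuclidine (1.8 equiv), DMA/MTBE, 450 nm LEDs, rt
Reagents that add atoms: none
Why: Proposed new method: photochemical Ir/Ni deoxygenative alkenylation of an unprotected 1,3-diol – the unhindered primary C7–OH (not the neopentyl-like C5–OH) condenses with the benzoxazolium salt, and the adduct is oxidised by excited Ir(III), deprotonated by quinuclidine and β-fragments to the primary C7 radical; this radical is captured by the alkenyl–Ni(II) formed by stereoretentive oxidative addition of Ni(0) into C8–I, and reductive elimination from Ni(III) forges C7–C8 with 8E geometry and all three stereocentres, the acetate, the lactone and the furan untouched; the closest known reaction type is the metallaphotoredox deoxygenative arylation of NHC-activated alcohols with aryl halides (non-activated trisubstituted alkenyl iodides and free diols have not been shown), supported by alkyl-radical/alkenyl-halide Ni couplings such as step 5.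

## Compound list
1 | (S)-epichlorohydrin | ClC[C@@H]1CO1 | starting material
2 | (S)-1-chloropent-4-yn-2-ol | C#CC[C@H](O)CCl | intermediate
3 | (S)-hex-1-en-5-yn-3-ol | C#CC[C@H](O)C=C | intermediate
4 | (3S,5E)-6-iodo-5-methylhexa-1,5-dien-3-ol | O[C@H](C=C)C/C(C)=C/I | intermediate
5 | 3-(furan-3-yl)propanoic acid | OC(=O)CCc1ccoc1 | starting material
6 | 1,3-dioxoisoindolin-2-yl 3-(furan-3-yl)propanoate | O=C(CCc1ccoc1)ON1C(=O)c2ccccc2C1=O | intermediate
7 | (3S,5E)-8-(furan-3-yl)-5-methylocta-1,5-dien-3-ol | O[C@H](C=C)C/C(C)=C/CCc1ccoc1 | intermediate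
8 | (2Z,4S,6E)-9-(furan-3-yl)-6-methyl-2-(Bpin)nona-2,6-dien-4-ol | O[C@H](/C=C(\C)B1OC(C)(C)C(C)(C)O1)C/C(C)=C/CCc1ccoc1 | intermediate
9 | (2E,4S,6E)-9-(furan-3-yl)-2-iodo-6-methylnona-2,6-dien-4-ol | O[C@H](/C=C(\C)I)C/C(C)=C/CCc1ccoc1 | intermediate
10 | (2E,4S,6E)-9-(furan-3-yl)-2-iodo-6-methylnona-2,6-dien-4-yl acetate | CC(=O)O[C@H](/C=C(\C)I)C/C(C)=C/CCc1ccoc1 | intermediate
11 | potassium (R)-oxirane-2-carboxylate | [K+].[O-]C(=O)[C@H]1CO1 | starting material
12 | S-ethyl (R)-oxirane-2-carbothioate | CCSC(=O)[C@H]1CO1 | intermediate
13 | ethyl 4-[(2R)-oxiran-2-yl]-4-oxobutanoate | CCOC(=O)CCC(=O)[C@H]1CO1 | intermediate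
14 | (5S)-5-methyl-5-[(2R)-oxiran-2-yl]oxolan-2-one | C1O[C@H]1[C@]2(C)CCC(=O)O2 | intermediate
15 | (5S)-5-[(1R)-1-hydroxybut-3-en-1-yl]-5-methyloxolan-2-one | C=CC[C@@H](O)[C@]1(C)CCC(=O)O1 | intermediate
16 | (5S)-5-[(1R)-1,3-dihydroxypropyl]-5-methyloxolan-2-one | OCC[C@@H](O)[C@]1(C)CCC(=O)O1 | intermediate
17 | 10-acetylirciformonin B (4S,5R,10S,8E,12E) | CC(=O)O[C@H](/C=C(\C)CC[C@@H](O)[C@]1(C)CCC(=O)O1)C/C(C)=C/CCc1ccoc1 | target

## Totals and risks
Total steps: 14.
Longest linear sequence: 8 (steps 1, 2, 3, 5, 6, 7, 8, 14).

The three steps most likely to fail: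

1. **Step 14 (the proposed new coupling).** The risks are Ni(0) ionising the allylic acetate, protodeiodination, and adduct formation at C5–OH.
   Fallback (known chemistry): convert the primary OH of 16 selectively to the iodide (I2, PPh3, imidazole). Then join it to 10 by an established Ni/bipyridine electroreductive cross-electrophile coupling of an alkyl iodide with an alkenyl iodide (undivided cell, sacrificial anode).

2. **Step 6 (cross-metathesis to a hindered trisubstituted alkenyl boronate next to a secondary carbinol).** The risks are low conversion, eroded geometry, and Ru–H isomerisation of the allylic alcohol.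
   Fallback: abandon metathesis and use olefination. Start from the enantiomerically matching silyl glycidyl ether instead of 1, so that C9 is carried as a protected CH2OH through steps 1, 3 and 5. Acetylate C10–OH, unmask and oxidise C9 to the α-acetoxy aldehyde, then make 8-type boronate by boron-Wittig reaction with 1,1-bis(pinacolboryl)ethane/LiTMP.

3. **Step 11 (chelation-controlled addition to the base- and Lewis-acid-sensitive epoxy ketone).** The risks are modest dr, Payne rearrangement, and bromohydrin formation.
   Fallback: open methyl (R)-glycidate with the vinyl cuprate first and protect C5–OH as a BOM ether. Build the keto ester via the thioester/zinc homoenolate and add MeMgBr under classical α-alkoxy Cram-chelate control. Then ozonise/reduce and remove the BOM group by hydrogenolysis; at that stage the fragment contains no alkene.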